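**Retrosynthetic overview**

1. The trisubstituted E-enal C=C is opened by a retro-aldol self-condensation into two molecules of one protected 12-(piperidin-6-yl)dodecanal, so both rings come from a single monomer.
2. The C12 arm is cut next to the ring: cross-metathesis of a 6-vinylpiperidine with dodec-11-en-1-ol, then hydrogenation and alcohol oxidation.
3. The strategy rests on the N1–C6 bond of each 2-methylpiperidin-3-ol ring (N1, C2–C6), whose C6 chain is cis to the C2 methyl. It is made by intramolecular N-allylation of an N-Boc amino (E)-allylic alcohol under divalent palladium, which leaves the chain as a vinyl group.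
4. The acyclic precursor comes from the Weinreb amide of N-Boc-L-alanine (C2 and its methyl): butenyl ketone, Felkin–Anh reduction (C3), MOM ether, acrylate cross-metathesis, ester reduction.
5. Ring order: the one piperidine ring of the monomer is closed in step 6; the second ring of the target arrives when two monomers are joined in step 10.

Key step: step 6

Remark: ring atoms are numbered N1, C2 (methyl), C3 (oxygen), C6 (side chain) throughout; amide 1 and Grignard solution 2 are taken as catalogue reagents (1 is otherwise one amide coupling away from N-Boc-L-alanine).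

**Route**

Step 1
Reactants: 1 N-Boc-L-alanine N-methoxy-N-methylamide; 2 but-3-enylmagnesium bromide
Product: 3 tert-butyl (S)-(3-oxohept-6-en-2-yl)carbamate
Conditions: 2 (3 equiv, THF solution), THF, −20 °C to rt; aq. NH4Cl
Reagents that add atoms: none
Why: Weinreb ketone synthesis, in which the N-magnesiated carbamate and the stable magnesium chelate of the tetrahedral adduct prevent over-addition and enolisation, so the ketone should form with the C2 configuration intact and no new stereocentre.

Step 2
Reactants: 3 tert-butyl (S)-(3-oxohept-6-en-2-yl)carbamate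
Product: 4 tert-butyl [(2S,3S)-3-hydroxyhept-6-en-2-yl]carbamate
Conditions: LiBH(s-Bu)3 (1.5 equiv), THF, −78 °C; aq. NH4Cl
Reagents that add atoms: none
Why: Felkin–Anh-controlled hydride reduction, in which the bulky, weakly chelating trialkylborohydride should approach anti to the carbamate nitrogen and past the C2 hydrogen instead of the methyl, setting C3 as S (syn to nitrogen); any anti epimer is removed by chromatography and can be recycled by reoxidation to 3.

Step 3
Reactants: 4 tert-butyl [(2S,3S)-3-hydroxyhept-6-en-2-yl]carbamate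
Product: 5 tert-butyl [(2S,3S)-3-(methoxymethoxy)hept-6-en-2-yl]carbamate
Conditions: MOMCl, i-Pr2NEt, CH2Cl2, 0 °C to rt
Reagents that add atoms: chloromethyl methyl ether (MOMCl), COCCl
Why: O-alkylation of the secondary alcohol to the MOM acetal with a hindered amine base leaves the weakly nucleophilic carbamate N–H alone and creates no stereocentre.

Step 4
Reactants: 5 tert-butyl [(2S,3S)-3-(methoxymethoxy)hept-6-en-2-yl]carbamate; 6 methyl acrylate
Product: 7 methyl (2E,6S,7S)-7-[(tert-butoxycarbonyl)amino]-6-(methoxymethoxy)oct-2-enoate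
Conditions: second-generation Grubbs catalyst (5 mol%), 6 (3 equiv), CH2Cl2, 40 °C
Reagents that add atoms: none
Why: Olefin cross-metathesis between an unhindered terminal alkene and an electron-poor acrylate that does not readily homodimerise should give the E-enoate selectively with ethene as the only co-product, Boc and MOM being inert to the ruthenium carbene.

Step 5
Reactants: 7 methyl (2E,6S,7S)-7-[(tert-butoxycarbonyl)amino]-6-(methoxymethoxy)oct-2-enoate
Product: 8 tert-butyl [(2S,3S,6E)-8-hydroxy-3-(methoxymethoxy)oct-6-en-2-yl]carbamate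
Conditions: i-Bu2AlH (3.5 equiv), CH2Cl2, −78 °C; aq. KNaC4H4O6
Reagents that add atoms: none
Why: 1,2-Reduction of the conjugated ester by the aluminium hydride at low temperature should give the geometrically pure E-allylic alcohol, the carbamate being only deprotonated and the acetal untouched.

Step 6
Reactants: 8 tert-butyl [(2S,3S,6E)-8-hydroxy-3-(methoxymethoxy)oct-6-en-2-yl]carbamate
Product: 9 tert-butyl (2S,3S,6S)-6-ethenyl-3-(methoxymethoxy)-2-methylpiperidine-1-carboxylate
Conditions: PdCl2(MeCN)2 (10 mol%), THF, 0 °C to rt
Reagents that add atoms: none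
Why: Divalent palladium, anchored by the allylic hydroxyl, forms a π-complex with the C6=C7 alkene; the carbamate nitrogen adds to C6 on the face opposite the metal (anti-aminopalladation), and the resulting C7–Pd bond collapses by syn elimination of Pd–OH across C7–C8, which unveils the vinyl group and gives back divalent palladium with no change of oxidation state. The closest known reaction type is the PdCl2(MeCN)2-catalysed cyclisation of N-carbamoyl amino allylic alcohols to 2-vinylpiperidines, formally an intramolecular SN2′ N-allylation. The piperidine ring closes through N1–C6 in the 6-exo-trig mode. The new C6 stereocentre is governed by allylic (A1,3) strain with the planar N-Boc group: in the chair-like transition state the C2 methyl and the C6 alkenyl arm both turn axial to escape the carbamate, so the vinyl group should be delivered cis to the methyl while the C3 OMOM group sits equatorial. The step needs 2,6-cis diastereoselectivity and attack of nitrogen at C6 and not at C8; the first is secured by the N-Boc carbamate flanking the C2 methyl, the second by hydroxyl-directed coordination of palladium and the preference for a six-membered over an eight-membered ring.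

Step 7
Reactants: 9 tert-butyl (2S,3S,6S)-6-ethenyl-3-(methoxymethoxy)-2-methylpiperidine-1-carboxylate; 10 dodec-11-en-1-ol
Product: 11 tert-butyl (2S,3S,6S)-6-[(1E)-12-hydroxydodec-1-en-1-yl]-3-(methoxymethoxy)-2-methylpiperidine-1-carboxylate
Conditions: second-generation Grubbs catalyst (5–10 mol%), 10 (3 equiv), CH2Cl2, 40 °C
Reagents that add atoms: none
Why: Olefin cross-metathesis of the monosubstituted vinyl group with an excess of the unhindered terminal alkenol (whose homodimer is itself a competent partner) should give the E-disubstituted alkene without touching C6, and the alkene geometry is immaterial because the double bond is hydrogenated next.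

Step 8
Reactants: 11 tert-butyl (2S,3S,6S)-6-[(1E)-12-hydroxydodec-1-en-1-yl]-3-(methoxymethoxy)-2-methylpiperidine-1-carboxylate
Product: 12 tert-butyl (2S,3S,6R)-6-(12-hydroxydodecyl)-3-(methoxymethoxy)-2-methylpiperidine-1-carboxylate
Conditions: H2 (1 atm), 10% Pd/C, EtOAc, rt
Reagents that add atoms: none
Why: Heterogeneous catalytic hydrogenation saturates the disubstituted alkene, while carbamate, acetal and primary alcohol are stable to hydrogen over palladium on carbon in a neutral solvent (the C6 descriptor changes to R only through the priority rules).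

Step 9
Reactants: 12 tert-butyl (2S,3S,6R)-6-(12-hydroxydodecyl)-3-(methoxymethoxy)-2-methylpiperidine-1-carboxylate
Product: 13 tert-butyl (2S,3S,6R)-3-(methoxymethoxy)-2-methyl-6-(12-oxododecyl)piperidine-1-carboxylate
Conditions: TEMPO (10 mol%), PhI(OAc)2 (1.2 equiv), CH2Cl2, rt
Reagents that add atoms: none
Why: Nitroxyl-catalysed oxidation of a primary alcohol stops at the aldehyde and does not affect the carbamate or the acetal.

Step 10
Reactants: 13 tert-butyl (2S,3S,6R)-3-(methoxymethoxy)-2-methyl-6-(12-oxododecyl)piperidine-1-carboxylate (two molecules)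
Product: 15 bis-Boc bis-MOM E-enal dimer, via aldol adduct 14 (not isolated)
Conditions: pyrrolidine (20 mol%), PhCO2H (20 mol%), toluene, 50 °C
Reagents that add atoms: none
Why: Amine–acid-catalysed aldol self-condensation, in which the enamine of one aldehyde adds to a second molecule and the adduct loses water, should give the thermodynamically preferred E-2-alkyl-2-enal (β-chain trans to the formyl group), the carbamate-masked nitrogens being unable to interfere.

Step 11
Reactants: 15 bis-Boc bis-MOM E-enal dimer
Product: 16 (2E)-2-{10-[(2R,5S,6S)-5-hydroxy-6-methylpiperidin-2-yl]decyl}-14-[(2R,5S,6S)-5-hydroxy-6-methylpiperidin-2-yl]tetradec-2-enal (target)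
Conditions: 3 M aq. HCl–THF (1:1 v/v), 50 °C; evaporate; aq. NaHCO3, CHCl3 extraction
Reagents that add atoms: none
Why: Acid-mediated cleavage of both tert-butyl carbamates and hydrolysis of both MOM acetals should proceed without touching any stereocentre, the protonated amines being unable to condense with the enal, which is stable to aqueous acid and keeps its E geometry.

**Compound list**

1 | N-Boc-L-alanine N-methoxy-N-methylamide, tert-butyl (S)-{1-[methoxy(methyl)amino]-1-oxopropan-2-yl}carbamate | C[C@H](NC(=O)OC(C)(C)C)C(=O)N(C)OC | starting material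
2 | but-3-enylmagnesium bromide | C=CCC[Mg]Br | starting material
3 | tert-butyl (S)-(3-oxohept-6-en-2-yl)carbamate | C[C@H](NC(=O)OC(C)(C)C)C(=O)CCC=C | intermediate
4 | tert-butyl [(2S,3S)-3-hydroxyhept-6-en-2-yl]carbamate | C[C@H](NC(=O)OC(C)(C)C)[C@@H](O)CCC=C | intermediate
5 | tert-butyl [(2S,3S)-3-(methoxymethoxy)hept-6-en-2-yl]carbamate | C[C@H](NC(=O)OC(C)(C)C)[C@@H](OCOC)CCC=C | intermediate
6 | methyl acrylate | C=CC(=O)OC | starting material
7 | methyl (2E,6S,7S)-7-[(tert-butoxycarbonyl)amino]-6-(methoxymethoxy)oct-2-enoate | C[C@H](NC(=O)OC(C)(C)C)[C@@H](OCOC)CC/C=C/C(=O)OC | intermediate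
8 | tert-butyl [(2S,3S,6E)-8-hydroxy-3-(methoxymethoxy)oct-6-en-2-yl]carbamate | C[C@H](NC(=O)OC(C)(C)C)[C@@H](OCOC)CC/C=C/CO | intermediate
9 | tert-butyl (2S,3S,6S)-6-ethenyl-3-(methoxymethoxy)-2-methylpiperidine-1-carboxylate | C[C@@H]1N(C(=O)OC(C)(C)C)[C@H](C=C)CC[C@@H]1OCOC | intermediate
10 | dodec-11-en-1-ol | C=CCCCCCCCCCCO | starting material
11 | tert-butyl (2S,3S,6S)-6-[(1E)-12-hydroxydodec-1-en-1-yl]-3-(methoxymethoxy)-2-methylpiperidine-1-carboxylate | C[C@@H]1N(C(=O)OC(C)(C)C)[C@H](/C=C/CCCCCCCCCCO)CC[C@@H]1OCOC | intermediate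
12 | tert-butyl (2S,3S,6R)-6-(12-hydroxydodecyl)-3-(methoxymethoxy)-2-methylpiperidine-1-carboxylate | C[C@@H]1N(C(=O)OC(C)(C)C)[C@H](CCCCCCCCCCCCO)CC[C@@H]1OCOC | intermediate
13 | tert-butyl (2S,3S,6R)-3-(methoxymethoxy)-2-methyl-6-(12-oxododecyl)piperidine-1-carboxylate | C[C@@H]1N(C(=O)OC(C)(C)C)[C@H](CCCCCCCCCCCC=O)CC[C@@H]1OCOC | intermediate
14 | aldol adduct, di-tert-butyl 6,6′-(11-formyl-12-hydroxytricosane-1,23-diyl)bis[(2S,3S,6R)-3-(methoxymethoxy)-2-methylpiperidine-1-carboxylate], mixture of epimers at the two new carbons | C[C@@H]1N(C(=O)OC(C)(C)C)[C@H](CCCCCCCCCCCC(O)C(C=O)CCCCCCCCCC[C@@H]2CC[C@H](OCOC)[C@H](C)N2C(=O)OC(C)(C)C)CC[C@@H]1OCOC | intermediate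
15 | bis-Boc bis-MOM E-enal dimer, di-tert-butyl 6,6′-[(11E)-11-formyltricos-11-ene-1,23-diyl]bis[(2S,3S,6R)-3-(methoxymethoxy)-2-methylpiperidine-1-carboxylate] | C[C@@H]1N(C(=O)OC(C)(C)C)[C@H](CCCCCCCCCCC/C=C(/C=O)CCCCCCCCCC[C@@H]2CC[C@H](OCOC)[C@H](C)N2C(=O)OC(C)(C)C)CC[C@@H]1OCOC | intermediate
16 | (2E)-2-{10-[(2R,5S,6S)-5-hydroxy-6-methylpiperidin-2-yl]decyl}-14-[(2R,5S,6S)-5-hydroxy-6-methylpiperidin-2-yl]tetradec-2-enal (CNP0177491.1) | C[C@@H]1N[C@H](CCCCCCCCCCC/C=C(/C=O)CCCCCCCCCC[C@@H]2CC[C@H](O)[C@H](C)N2)CC[C@@H]1O | target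

**Step count**

Total step count: 11. Longest linear sequence: 11 steps (1 to 16).

**Three steps most likely to fail**

Step 6 (key step). The cyclisation may leak from the axial–axial chair into other transition states, eroding the 2,6-cis selectivity. The alkylpalladium intermediate may also be diverted into β-hydride elimination with deposition of palladium metal, which stalls turnover. The fallback sets out from enoate 7 and returns at alcohol 12. Catalytic KOt-Bu in THF (−20 °C to rt) should bring about a reversible intramolecular aza-Michael addition of the carbamate, which under the same allylic strain should settle on the 2,6-cis ester tert-butyl (2S,3S,6S)-6-(2-methoxy-2-oxoethyl)-3-(methoxymethoxy)-2-methylpiperidine-1-carboxylate F1. Partial reduction with i-Bu2AlH (toluene, −78 °C) would give the aldehyde tert-butyl (2S,3S,6S)-3-(methoxymethoxy)-2-methyl-6-(2-oxoethyl)piperidine-1-carboxylate F2. A Wittig reaction with the ylide from (10-hydroxydecyl)triphenylphosphonium bromide F3 (made from 10-bromodecan-1-ol and PPh3 in MeCN at reflux; ylide with NaN(SiMe3)2, 2 equiv, THF, −78 °C to rt) would give the alkenol tert-butyl (2S,3S,6S)-6-[(2Z)-12-hydroxydodec-2-en-1-yl]-3-(methoxymethoxy)-2-methylpiperidine-1-carboxylate F4. Hydrogenation of F4 (H2, Pd/C, EtOAc) gives 12, so steps 6 to 8 are bypassed.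

Step 7. Turnover at the vinyl group next to the N-Boc-bearing carbon may be slow, so that homodimerisation of 10 and ruthenium-hydride-mediated alkene migration take over. The fallback sets out from vinylpiperidine 9 and returns at alcohol 12. Anti-Markovnikov hydroboration with 9-BBN (THF, rt) would give the alkylborane tert-butyl (2S,3S,6R)-6-[2-(9-borabicyclo[3.3.1]nonan-9-yl)ethyl]-3-(methoxymethoxy)-2-methylpiperidine-1-carboxylate F5, which is not isolated. It would be coupled in the same flask with commercial (10-bromodecyloxy)(tert-butyl)dimethylsilane in an alkyl–alkyl Suzuki–Miyaura reaction (Pd(OAc)2, PCy3, K3PO4·H2O, THF, rt) to the silyl ether tert-butyl (2S,3S,6R)-6-{12-[(tert-butyldimethylsilyl)oxy]dodecyl}-3-(methoxymethoxy)-2-methylpiperidine-1-carboxylate F6. Bu4NF in THF then frees 12, so steps 7 and 8 are replaced.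

Step 2. Facial selectivity of hydride delivery may be poor if a hydrogen-bonded or lithium-chelated conformer competes with the Felkin–Anh conformer and leads to the anti alcohol. The fallback sets out from amide 1 and returns at alcohol 4. LiAlH4 (THF, 0 °C) would reduce 1 to tert-butyl (S)-(1-oxopropan-2-yl)carbamate (N-Boc-L-alaninal) F7, which is used at once to avoid epimerisation. Addition of Grignard reagent 2 (THF, −78 °C) under Cram-chelate control should then give 4 directly, because the chelated conformer, which is harmful in the reduction, here places the carbon nucleophile anti to the methyl and so favours the syn isomer; steps 1 and 2 are replaced.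

**Further compounds**

F1 | step 6 | tert-butyl (2S,3S,6S)-6-(2-methoxy-2-oxoethyl)-3-(methoxymethoxy)-2-methylpiperidine-1-carboxylate | C[C@@H]1N(C(=O)OC(C)(C)C)[C@H](CC(=O)OC)CC[C@@H]1OCOC
F2 | step 6 | tert-butyl (2S,3S,6S)-3-(methoxymethoxy)-2-methyl-6-(2-oxoethyl)piperidine-1-carboxylate | C[C@@H]1N(C(=O)OC(C)(C)C)[C@H](CC=O)CC[C@@H]1OCOC
F3 | step 6 | (10-hydroxydecyl)triphenylphosphonium bromide | OCCCCCCCCCC[P+](c1ccccc1)(c1ccccc1)c1ccccc1.[Br-]
F4 | step 6 | tert-butyl (2S,3S,6S)-6-[(2Z)-12-hydroxydodec-2-en-1-yl]-3-(methoxymethoxy)-2-methylpiperidine-1-carboxylate | C[C@@H]1N(C(=O)OC(C)(C)C)[C@H](C/C=C\CCCCCCCCCO)CC[C@@H]1OCOC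
F5 | step 7 | tert-butyl (2S,3S,6R)-6-[2-(9-borabicyclo[3.3.1]nonan-9-yl)ethyl]-3-(methoxymethoxy)-2-methylpiperidine-1-carboxylate | C[C@@H]1N(C(=O)OC(C)(C)C)[C@H](CCB2C3CCCC2CCC3)CC[C@@H]1OCOC
F6 | step 7 | tert-butyl (2S,3S,6R)-6-{12-[(tert-butyldimethylsilyl)oxy]dodecyl}-3-(methoxymethoxy)-2-methylpiperidine-1-carboxylate | C[C@@H]1N(C(=O)OC(C)(C)C)[C@H](CCCCCCCCCCCCO[Si](C)(C)C(C)(C)C)CC[C@@H]1OCOC
F7 | step 2 | tert-butyl (S)-(1-oxopropan-2-yl)carbamate (N-Boc-L-alaninal) | C[C@H](NC(=O)OC(C)(C)C)C=O
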